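The cyclopentene ring (C1, C2, C3, C3a, C7a; 1H-indene numbering) is disconnected at its C2=C3 double bond, read as the scar of an extruded SO2: it is a ring-contracted thiane 1,1-dioxide. The key step, a Ramberg–Bäcklund reaction, converts the six-membered sulfone ring of a trans-fused bicyclic sulfone into the five-membered carbocycle and installs the trisubstituted alkene with its ethyl group in one operation, delivering the target acid directly. The precursor comes from an intramolecular Diels–Alder reaction of a sulfone-tethered tetraene acid; the two allylic stereocentres flanking sulfur (C1 permanent, C3 temporary) fix both π-faces, and the temporary one is erased on contraction.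

Key step: step 14

Remark: atom labels C1–C7a are those of the 1H-indene skeleton of the target and are used for the corresponding atoms of all intermediates; L-proline-catalysed α-aminoxylation of butanal is assumed to give the (R)-aldehyde, as it does for other linear aldehydes.

Step 1
Reactants: 1 (2S)-3-(acetylsulfanyl)-2-methylpropanoic acid
Product: 2 (2S)-2-methyl-3-sulfanylpropan-1-ol
Conditions: LiAlH4, THF, 0 °C → reflux; then 1 M HCl
Reagents that add atoms: none
Why: Hydride reduction: LiAlH4 takes the carboxylic acid to the primary alcohol and cleaves the thioacetate to the thiol (acetyl leaves as ethanol); the stereocentre is untouched because the carboxylate does not enolise.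

Step 2
Reactants: 3 butanal; 4 methyl 2-(triphenyl-λ5-phosphanylidene)propanoate
Product: 6 methyl (2E,4R)-2-methyl-4-[(phenylamino)oxy]hex-2-enoate, via aminoxy aldehyde 5 (not isolated)
Conditions: PhNO, L-proline (10 mol %), CHCl3, 4 °C; then 4, 0 °C → rt
Reagents that add atoms: nitrosobenzene, O=Nc1ccccc1
Why: Proline-catalysed α-aminoxylation (enamine catalysis; the carboxylic acid of L-proline steers the nitroso oxygen to one enamine face and sets the (R) centre), followed in the same flask by an E-selective Wittig olefination with the stabilised ylide, which traps the configurationally labile aldehyde 5.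

Step 3
Reactants: 6 methyl (2E,4R)-2-methyl-4-[(phenylamino)oxy]hex-2-enoate
Product: 7 methyl (2E,4R)-4-hydroxy-2-methylhex-2-enoate
Conditions: Zn, AcOH, THF, rt
Reagents that add atoms: none
Why: Reductive N–O cleavage by Zn/AcOH breaks only the weak N–O bond and leaves the enoate and the C–O stereocentre intact.

Step 4
Reactants: 7 methyl (2E,4R)-4-hydroxy-2-methylhex-2-enoate
Product: 8 methyl (2E,4R)-4-[(methanesulfonyl)oxy]-2-methylhex-2-enoate
Conditions: MsCl, Et3N, CH2Cl2, −20 °C
Reagents that add atoms: methanesulfonyl chloride, CS(=O)(=O)Cl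
Why: Mesylation (sulfonate ester formation) occurs at oxygen with retention at carbon, and the electron-poor allylic mesylate should not ionise.

Step 5
Reactants: 2 (2S)-2-methyl-3-sulfanylpropan-1-ol; 8 methyl (2E,4R)-4-[(methanesulfonyl)oxy]-2-methylhex-2-enoate
Product: 9 methyl (2E,4S)-4-{[(2S)-3-hydroxy-2-methylpropyl]sulfanyl}-2-methylhex-2-enoate
Conditions: K2CO3, DMF, 0 °C → rt
Reagents that add atoms: none
Why: SN2 thioetherification: the soft thiolate of 2 (formed selectively over the alkoxide) displaces the allylic mesylate with inversion, giving the (4S) sulfide that becomes the temporary C3 centre; SN2′ attack is blocked by the fully substituted α-carbon.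

Step 6
Reactants: 9 methyl (2E,4S)-4-{[(2S)-3-hydroxy-2-methylpropyl]sulfanyl}-2-methylhex-2-enoate
Product: 10 methyl (2E,4S)-2-methyl-4-{[(2S)-2-methyl-3-oxopropyl]sulfanyl}hex-2-enoate
Conditions: Dess–Martin periodinane, CH2Cl2, 0 °C → rt
Reagents that add atoms: none
Why: Dess–Martin oxidation of the primary alcohol under neutral conditions should leave the thioether unoxidised and the α-stereocentre (future C1) unepimerised.

Step 7
Reactants: 10 methyl (2E,4S)-2-methyl-4-{[(2S)-2-methyl-3-oxopropyl]sulfanyl}hex-2-enoate; 11 2-(triphenyl-λ5-phosphanylidene)propanal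
Product: 12 methyl (2E,4S)-4-{[(2S,3E)-2,4-dimethyl-5-oxopent-3-en-1-yl]sulfanyl}-2-methylhex-2-enoate
Conditions: toluene, 80 °C
Reagents that add atoms: none
Why: Wittig olefination with the formyl-stabilised ylide gives the (E)-trisubstituted enal under neutral conditions that should not epimerise the α-methyl aldehyde.

Step 8
Reactants: 13 triphenyl(propyl)phosphonium bromide; 14 ethyl formate
Product: 16 2-(triphenyl-λ5-phosphanylidene)butanal, via propylidene ylide 15 (not isolated)
Conditions: KOt-Bu (2 equiv), THF, 0 °C; then 14, 0 °C → rt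
Reagents that add atoms: none
Why: Wittig ylide formation followed by C-formylation with ethyl formate; the second equivalent of base deprotonates the acylphosphonium salt to the stabilised ylide.

Step 9
Reactants: 12 methyl (2E,4S)-4-{[(2S,3E)-2,4-dimethyl-5-oxopent-3-en-1-yl]sulfanyl}-2-methylhex-2-enoate; 16 2-(triphenyl-λ5-phosphanylidene)butanal
Product: 17 methyl (2E,4S)-4-{[(2S,3E,5E)-6-formyl-2,4-dimethylocta-3,5-dien-1-yl]sulfanyl}-2-methylhex-2-enoate
Conditions: toluene, 100 °C
Reagents that add atoms: none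
Why: Second Wittig homologation with the formyl ylide should give the (E,E)-dienal; the product, an α-ethyl dienal, is less electrophilic than 12 and should not react on.

Step 10
Reactants: 17 methyl (2E,4S)-4-{[(2S,3E,5E)-6-formyl-2,4-dimethylocta-3,5-dien-1-yl]sulfanyl}-2-methylhex-2-enoate; 18 diethyl [(2E)-3-phenylprop-2-en-1-yl]phosphonate
Product: 19 methyl (2E,4S)-4-{[(2S,3E,5E,7E,9E)-6-ethyl-2,4-dimethyl-10-phenyldeca-3,5,7,9-tetraen-1-yl]sulfanyl}-2-methylhex-2-enoate
Conditions: LiN(SiMe3)2, THF, −78 → 0 °C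
Reagents that add atoms: none
Why: Horner–Wadsworth–Emmons olefination with the allylic phosphonate anion (α-attack) forms the new disubstituted double bond with E geometry and completes the all-E tetraene.

Step 11
Reactants: 19 methyl (2E,4S)-4-{[(2S,3E,5E,7E,9E)-6-ethyl-2,4-dimethyl-10-phenyldeca-3,5,7,9-tetraen-1-yl]sulfanyl}-2-methylhex-2-enoate
Product: 20 (2E,4S)-4-{[(2S,3E,5E,7E,9E)-6-ethyl-2,4-dimethyl-10-phenyldeca-3,5,7,9-tetraen-1-yl]sulfanyl}-2-methylhex-2-enoic acid
Conditions: LiOH, THF/MeOH/H2O, rt; then 1 M HCl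
Reagents that add atoms: lithium hydroxide, [Li+].[OH-]
Why: Saponification (BAc2) of the unhindered enoate is done here because after cycloaddition the carboxyl sits on a quaternary carbon flanked by a second one; the weakly acidic γ-thio C–H should not be deprotonated by hydroxide.

Step 12
Reactants: 20 (2E,4S)-4-{[(2S,3E,5E,7E,9E)-6-ethyl-2,4-dimethyl-10-phenyldeca-3,5,7,9-tetraen-1-yl]sulfanyl}-2-methylhex-2-enoic acid
Product: 21 (2E,4S)-4-{[(2S,3E,5E,7E,9E)-6-ethyl-2,4-dimethyl-10-phenyldeca-3,5,7,9-tetraen-1-yl]sulfonyl}-2-methylhex-2-enoic acid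
Conditions: (NH4)6Mo7O24·4H2O (10 mol %), 30% H2O2, EtOH, 0 °C
Reagents that add atoms: hydrogen peroxide, OO
Why: Peroxomolybdate-catalysed oxygen transfer to sulfur (sulfide to sulfone) is much faster than epoxidation of unfunctionalised C=C, and at 0 °C the intermediate allylic sulfoxide should be oxidised on before a Mislow–Evans rearrangement can scramble C3.

Step 13
Reactants: 21 (2E,4S)-4-{[(2S,3E,5E,7E,9E)-6-ethyl-2,4-dimethyl-10-phenyldeca-3,5,7,9-tetraen-1-yl]sulfonyl}-2-methylhex-2-enoic acid
Product: 22 (1S,4S,4aS,7S,8R,8aS)-1,7-diethyl-4,5,8-trimethyl-2,2-dioxo-7-[(1E,3E)-4-phenylbuta-1,3-dien-1-yl]-3,4,4a,7,8,8a-hexahydro-1H-2λ6-isothiochromene-8-carboxylic acid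
Conditions: toluene (0.01 M), BHT, 110 °C
Reagents that add atoms: none
Why: Intramolecular Diels–Alder reaction of the (E)-enoic acid (C4=C3a) with the C7a=C7–C6=C5 diene through a chair-like sulfone tether with the carboxyl endo: 1,3-allylic strain makes C1–H eclipse the C7 methyl side and C3–H eclipse the C4 methyl side, so the C1 methyl and the C3 ethyl both sit equatorial and only the trans-fused transition state satisfies both, which sets C7a and C3a, while the E geometries of dienophile and diene terminus translate into the C4 and C5 quaternary centres.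

Step 14
Reactants: 22 (1S,4S,4aS,7S,8R,8aS)-1,7-diethyl-4,5,8-trimethyl-2,2-dioxo-7-[(1E,3E)-4-phenylbuta-1,3-dien-1-yl]-3,4,4a,7,8,8a-hexahydro-1H-2λ6-isothiochromene-8-carboxylic acid
Product: 25 (1R,3aR,4R,5S,7aS)-3,5-diethyl-1,4,7-trimethyl-5-[(1E,3E)-4-phenylbuta-1,3-dien-1-yl]-3a,4,5,7a-tetrahydro-1H-indene-4-carboxylic acid, via α-bromo sulfone 23 (not isolated), via episulfone 24 (not isolated)
Conditions: CBr2F2, KOH/Al2O3, t-BuOH/CH2Cl2, 0 °C → rt; then 1 M HCl
Reagents that add atoms: none
Why: The sulfone is deprotonated at its more accessible α-CH2 (C2) and the carbanion is brominated by CBr2F2 to give 23; deprotonation at the other α-carbon (C3–H) and 1,3-displacement of bromide close the episulfone 24, and cheletropic loss of SO2 leaves the C2=C3 double bond, which is the Ramberg–Bäcklund reaction, a known ring contraction of thiane 1,1-dioxides to cyclopentenes. The only ring closed is the three-membered thiirane dioxide of 24, by 3-exo-tet attack of the C3 carbanion on C2 with the C–Br bond equatorial (W arrangement, reachable because the α-bromide epimerises under the base); its collapse turns the six-membered sulfone ring into the five-membered carbocycle. No stereocentre is created: the temporary C3 centre becomes sp2, and C1, C3a and C7a, which are β to sulfur and not acidic, keep the configuration set in step 13, so the trans ring fusion is carried over. The step needs chemoselectivity, since monohalogenation and closure must beat polyhalogenation at C2 and carbene addition to the C6=C7 and dienyl double bonds; CBr2F2 in place of CCl4 and the non-enolisable carboxylate on a quaternary carbon should secure this, and either site of first halogenation leads to the same alkene.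

Compound list
1 | (2S)-3-(acetylsulfanyl)-2-methylpropanoic acid | CC(=O)SC[C@@H](C)C(=O)O | starting material
2 | (2S)-2-methyl-3-sulfanylpropan-1-ol | SC[C@@H](C)CO | intermediate
3 | butanal | CCCC=O | starting material
4 | methyl 2-(triphenyl-λ5-phosphanylidene)propanoate | COC(=O)C(C)=P(c1ccccc1)(c1ccccc1)c1ccccc1 | starting material
5 | (2R)-2-[(phenylamino)oxy]butanal | CC[C@H](C=O)ONc1ccccc1 | intermediate
6 | methyl (2E,4R)-2-methyl-4-[(phenylamino)oxy]hex-2-enoate | CC[C@H](/C=C(\C)C(=O)OC)ONc1ccccc1 | intermediate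
7 | methyl (2E,4R)-4-hydroxy-2-methylhex-2-enoate | CC[C@H](/C=C(\C)C(=O)OC)O | intermediate
8 | methyl (2E,4R)-4-[(methanesulfonyl)oxy]-2-methylhex-2-enoate | CC[C@H](/C=C(\C)C(=O)OC)OS(C)(=O)=O | intermediate
9 | methyl (2E,4S)-4-{[(2S)-3-hydroxy-2-methylpropyl]sulfanyl}-2-methylhex-2-enoate | CC[C@@H](/C=C(\C)C(=O)OC)SC[C@@H](C)CO | intermediate
10 | methyl (2E,4S)-2-methyl-4-{[(2S)-2-methyl-3-oxopropyl]sulfanyl}hex-2-enoate | CC[C@@H](/C=C(\C)C(=O)OC)SC[C@@H](C)C=O | intermediate
11 | 2-(triphenyl-λ5-phosphanylidene)propanal | CC(C=O)=P(c1ccccc1)(c1ccccc1)c1ccccc1 | starting material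
12 | methyl (2E,4S)-4-{[(2S,3E)-2,4-dimethyl-5-oxopent-3-en-1-yl]sulfanyl}-2-methylhex-2-enoate | CC[C@@H](/C=C(\C)C(=O)OC)SC[C@@H](C)/C=C(\C)C=O | intermediate
13 | triphenyl(propyl)phosphonium bromide | CCC[P+](c1ccccc1)(c1ccccc1)c1ccccc1.[Br-] | starting material
14 | ethyl formate | CCOC=O | starting material
15 | triphenyl(propylidene)-λ5-phosphane | CCC=P(c1ccccc1)(c1ccccc1)c1ccccc1 | intermediate
16 | 2-(triphenyl-λ5-phosphanylidene)butanal | CCC(C=O)=P(c1ccccc1)(c1ccccc1)c1ccccc1 | intermediate
17 | methyl (2E,4S)-4-{[(2S,3E,5E)-6-formyl-2,4-dimethylocta-3,5-dien-1-yl]sulfanyl}-2-methylhex-2-enoate | CC[C@@H](/C=C(\C)C(=O)OC)SC[C@@H](C)/C=C(C)/C=C(\CC)C=O | intermediate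
18 | diethyl [(2E)-3-phenylprop-2-en-1-yl]phosphonate | CCOP(=O)(C/C=C/c1ccccc1)OCC | starting material
19 | methyl (2E,4S)-4-{[(2S,3E,5E,7E,9E)-6-ethyl-2,4-dimethyl-10-phenyldeca-3,5,7,9-tetraen-1-yl]sulfanyl}-2-methylhex-2-enoate | CC[C@@H](/C=C(\C)C(=O)OC)SC[C@@H](C)/C=C(C)/C=C(CC)/C=C/C=C/c1ccccc1 | intermediate
20 | (2E,4S)-4-{[(2S,3E,5E,7E,9E)-6-ethyl-2,4-dimethyl-10-phenyldeca-3,5,7,9-tetraen-1-yl]sulfanyl}-2-methylhex-2-enoic acid | CC[C@@H](/C=C(\C)C(=O)O)SC[C@@H](C)/C=C(C)/C=C(CC)/C=C/C=C/c1ccccc1 | intermediate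
21 | (2E,4S)-4-{[(2S,3E,5E,7E,9E)-6-ethyl-2,4-dimethyl-10-phenyldeca-3,5,7,9-tetraen-1-yl]sulfonyl}-2-methylhex-2-enoic acid | CC[C@@H](/C=C(\C)C(=O)O)S(=O)(=O)C[C@@H](C)/C=C(C)/C=C(CC)/C=C/C=C/c1ccccc1 | intermediate
22 | (1S,4S,4aS,7S,8R,8aS)-1,7-diethyl-4,5,8-trimethyl-2,2-dioxo-7-[(1E,3E)-4-phenylbuta-1,3-dien-1-yl]-3,4,4a,7,8,8a-hexahydro-1H-2λ6-isothiochromene-8-carboxylic acid (trans-fused; sulfur between C2 and C3 of the target numbering) | CC[C@@H]1S(=O)(=O)C[C@@H](C)[C@@H]2C(C)=C[C@@](/C=C/C=C/c3ccccc3)(CC)[C@](C)(C(=O)O)[C@@H]12 | intermediate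
23 | 3-bromo derivative of 22 (bromine on the CH2 next to sulfur, either epimer) | CC[C@@H]1S(=O)(=O)C(Br)[C@@H](C)[C@@H]2C(C)=C[C@@](/C=C/C=C/c3ccccc3)(CC)[C@](C)(C(=O)O)[C@@H]12 | intermediate
24 | episulfone: thiirane 1,1-dioxide bridging C2 and C3 of the trans-fused hydrindene acid | CCC12C([C@@H](C)[C@@H]3C(C)=C[C@@](/C=C/C=C/c4ccccc4)(CC)[C@](C)(C(=O)O)[C@@H]13)S2(=O)=O | intermediate
25 | (1R,3aR,4R,5S,7aS)-3,5-diethyl-1,4,7-trimethyl-5-[(1E,3E)-4-phenylbuta-1,3-dien-1-yl]-3a,4,5,7a-tetrahydro-1H-indene-4-carboxylic acid | CCC1=C[C@@H](C)[C@@H]2C(C)=C[C@@](/C=C/C=C/c3ccccc3)(CC)[C@](C)(C(=O)O)[C@@H]12 | target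

Total steps: 14. Longest linear sequence: 12 steps (butanal 3 to 25 through steps 2, 3, 4, 5, 6, 7, 9, 10, 11, 12, 13 and 14).

Steps most likely to fail

Step 13. The cycloaddition may be too slow below the temperature at which a 1,5-hydrogen shift from the inside ethyl group into the diene sets in, or the endo preference may erode so that the cis-fused isomer forms as well. The fallback sets out from 19 and replaces thermal activation by Lewis-acid activation of an ester. Oxidation of 19 with (NH4)6Mo7O24·4H2O/H2O2 in EtOH at 0 °C should give the sulfone methyl ester F1. EtAlCl2 (1 equiv) in CH2Cl2 at −40 → 0 °C should then promote the endo-selective intramolecular Diels–Alder reaction to the bicyclic sulfone methyl ester F2. SN2 demethylation of F2 with n-PrSLi in HMPA at rt, where attack at the methyl group makes the hindered carbonyl irrelevant, comes back to the route at 22.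

Step 14. Deprotonation at the hindered tertiary C3–H may be slower than a second bromination at C2 or than carbene capture by the electron-rich double bonds, so that closure to the episulfone is outrun. The fallback sets out from 22 and separates halogenation from extrusion. LiN(i-Pr)2 (2.1 equiv) in THF at −78 °C followed by C2Cl6 should give, after work-up, the isolated mono-α-chloro sulfone F3 with no excess halogen source and no carbene precursor present. KOt-Bu in THF at 0 °C → rt should then effect closure and loss of SO2, and the fallback comes back to the route at 25.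

Step 12. Oxygen transfer may reach the electron-rich tetraene, or the intermediate allylic sulfoxide may undergo Mislow–Evans equilibration before the second oxidation and scramble C3 and the enoate geometry. The fallback sets out from 20 and defers the oxidation until the tetraene is consumed. Heating 20 in toluene with BHT at 110 °C should give, through the same chair-like transition state, the bicyclic sulfide acid F4, in which sulfur is no longer allylic. Oxidation of F4 with (NH4)6Mo7O24·4H2O/H2O2 in EtOH comes back to the route at 22.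

Further compounds
F1 | step 13 | methyl (2E,4S)-4-{[(2S,3E,5E,7E,9E)-6-ethyl-2,4-dimethyl-10-phenyldeca-3,5,7,9-tetraen-1-yl]sulfonyl}-2-methylhex-2-enoate | CC[C@@H](/C=C(\C)C(=O)OC)S(=O)(=O)C[C@@H](C)/C=C(C)/C=C(CC)/C=C/C=C/c1ccccc1
F2 | step 13 | methyl (1S,4S,4aS,7S,8R,8aS)-1,7-diethyl-4,5,8-trimethyl-2,2-dioxo-7-[(1E,3E)-4-phenylbuta-1,3-dien-1-yl]-3,4,4a,7,8,8a-hexahydro-1H-2λ6-isothiochromene-8-carboxylate | CC[C@@H]1S(=O)(=O)C[C@@H](C)[C@@H]2C(C)=C[C@@](/C=C/C=C/c3ccccc3)(CC)[C@](C)(C(=O)OC)[C@@H]12
F3 | step 14 | 3-chloro derivative of 22 (chlorine on the CH2 next to sulfur, either epimer) | CC[C@@H]1S(=O)(=O)C(Cl)[C@@H](C)[C@@H]2C(C)=C[C@@](/C=C/C=C/c3ccccc3)(CC)[C@](C)(C(=O)O)[C@@H]12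
F4 | step 12 | (1S,4S,4aS,7S,8R,8aS)-1,7-diethyl-4,5,8-trimethyl-7-[(1E,3E)-4-phenylbuta-1,3-dien-1-yl]-3,4,4a,7,8,8a-hexahydro-1H-isothiochromene-8-carboxylic acid | CC[C@@H]1SC[C@@H](C)[C@@H]2C(C)=C[C@@](/C=C/C=C/c3ccccc3)(CC)[C@](C)(C(=O)O)[C@@H]12
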